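**Retrosynthetic overview**
1. Target 14 ⇐ vinyl iodide 12 + butenyl boronate 13: a stereoretentive sp2–sp2 coupling attaches the (E)-butenyl unit to an exocyclic (Z)-iodomethylidene.
2. 12 ⇐ furan 8 in one flask: oxidative dearomatisation of the furan to a cis-ene-dione/ynone, then a TMSI-triggered, chiral-Lewis-acid-catalysed iodo-aldol closure of the C1–C5 ring bond. This one operation makes the cyclopentenone, the tertiary carbinol (1S) and the 5Z alkene.
3. 8 ⇐ dibromofuran 7: C5-selective ethynylation; the furan C4–Br becomes the ring C3–Br.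
4. 7 ⇐ furfural 1: formyl-directed 4,5-dibromination, then Wittig chain extension on the formyl carbon and alkene hydrogenation.
5. Ring order: the furan is bought, then opened; the cyclopentenone (the only ring of the target) is formed in step 5.

**Assumptions**
- The (S)-oxazaborolidinium salt is assumed to expose the Re face of the C9 ketone of 9 (giving 1S); this sense is not derived here, and the antipodal catalyst is used if the first run shows the opposite sense.
- Boronate 13 is taken as a catalogue reagent; alkene 6 is a Z/E mixture (Z major, drawn as Z), and both isomers give 7.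

**Step 1**
Reactants: 1 furfural (furan-2-carbaldehyde)
Product: 2 4,5-dibromofuran-2-carbaldehyde
Conditions: AlCl3 (2.5 eq, promoter), Br2 (2.2 eq), CH2Cl2, 0 °C → rt; ice/HCl
Reagents that add atoms: bromine (BrBr)
Why: Electrophilic aromatic bromination under swamping-Lewis-acid conditions, where the AlCl3-complexed formyl group shuts off C3 and ring opening so that bromine enters C5 and then C4.

**Step 2**
Reactants: 2 4,5-dibromofuran-2-carbaldehyde; 3 (6-carboxyhexyl)triphenylphosphonium bromide
Product: 6 methyl (7Z)-8-(4,5-dibromofuran-2-yl)oct-7-enoate, via ylide 4 (not isolated), via sodium carboxylate 5 (not isolated)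
Conditions: 3 (1.2 eq), NaHMDS (2.4 eq), THF, 0 °C; 2, −78 °C → rt; then MeI (3 eq), DMF, rt
Reagents that add atoms: iodomethane (CI)
Why: Wittig olefination with a non-stabilised carboxylate ylide (Z-major, geometry irrelevant because the alkene is reduced next), followed by SN2 O-methylation of the sodium carboxylate in the same flask.

**Step 3**
Reactants: 6 methyl (7Z)-8-(4,5-dibromofuran-2-yl)oct-7-enoate
Product: 7 methyl 8-(4,5-dibromofuran-2-yl)octanoate
Conditions: H2 (1 atm), RhCl(PPh3)3 (5 mol %), PhH–EtOH 1:1, rt
Reagents that add atoms: none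
Why: Homogeneous Wilkinson hydrogenation saturates the disubstituted alkene without hydrogenolysis of the C–Br bonds or reduction of the furan, and forms no co-product.

**Step 4**
Reactants: 7 methyl 8-(4,5-dibromofuran-2-yl)octanoate
Product: 8 methyl 8-(4-bromo-5-ethynylfuran-2-yl)octanoate
Conditions: HC≡CMgBr (1.5 eq) + ZnBr2 (1.6 eq), THF, 0 °C; then 7, Pd(PPh3)4 (5 mol %), THF, rt → 45 °C
Reagents that add atoms: ethynylmagnesium bromide (C#C[Mg]Br)
Why: Negishi alkynylation in which oxidative addition is much faster at the C5–Br next to the ring oxygen than at C4–Br and the alkynylzinc tolerates the ester, giving the terminal alkyne directly.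

**Step 5**
Reactants: 8 methyl 8-(4-bromo-5-ethynylfuran-2-yl)octanoate
Product: 12 methyl 8-[(1S,5Z)-3-bromo-1-hydroxy-5-(iodomethylidene)-4-oxocyclopent-2-en-1-yl]octanoate, via ynenedione 9 (not isolated), via iodoallenyl silyl ether 10 (not isolated), via silyl ether 11 (not isolated)
Conditions: DMDO (1.2 eq, acetone), CH2Cl2, −40 → 0 °C, volatiles off at ≤ 0 °C; then (S)-o-tolyl-oxazaborolidinium·NTf2 (20 mol %), TMSI (1.3 eq, slow addition), CH2Cl2, −78 °C; cold 1 M HCl–THF
Reagents that add atoms: dimethyldioxirane (CC1(C)OO1); iodotrimethylsilane (C[Si](C)(C)I)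
Why: Proposed new method: DMDO epoxidises the furan and the epoxide opens to the cis-ene-dione 9 (known furan dearomatisation), TMSI then adds 1,4 to the terminal ynone to give β-iodo siloxyallene 10, whose central carbon attacks the oxazaborolidinium-bound C9 ketone in an intramolecular Mukaiyama-type iodo-aldol (iodo-Morita–Baylis–Hillman) closure; the ketone approaches in the plane of the allene's H/I terminus from the side of the small H, which places iodine cis to the ring carbonyl (5Z), and the catalyst is assumed to screen the Si face so that bond formation on the Re face sets 1S; the closest known reactions are the chiral oxazaborolidinium-catalysed three-component coupling of TMSI, alkynones or propiolates and aldehydes to (Z)-β-iodo Morita–Baylis–Hillman adducts, and the aldol closure of furan-derived cis-ene-diones to 4-hydroxycyclopentenones.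

**Step 6**
Reactants: 12 methyl 8-[(1S,5Z)-3-bromo-1-hydroxy-5-(iodomethylidene)-4-oxocyclopent-2-en-1-yl]octanoate; 13 (E)-2-(but-1-en-1-yl)-4,4,5,5-tetramethyl-1,3,2-dioxaborolane
Product: 14 methyl 8-[(1S,5Z)-3-bromo-1-hydroxy-4-oxo-5-[(2E)-pent-2-en-1-ylidene]cyclopent-2-en-1-yl]octanoate
Conditions: PdCl2(dppf) (5 mol %), K3PO4 (2 eq), THF–H2O 10:1, 0 °C → rt, dark
Reagents that add atoms: none
Why: Suzuki–Miyaura coupling in which the β-iodoenone C–I bond undergoes oxidative addition far faster than the ring C–Br and both alkenyl partners couple with retention, so the 5Z and 2E geometries are carried into 14 and C1 is untouched.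

**Compound list**
1 | furfural (furan-2-carbaldehyde) | O=Cc1ccco1 | starting material
2 | 4,5-dibromofuran-2-carbaldehyde | O=Cc1cc(Br)c(Br)o1 | intermediate
3 | (6-carboxyhexyl)triphenylphosphonium bromide | OC(=O)CCCCCC[P+](c1ccccc1)(c1ccccc1)c1ccccc1.[Br-] | starting material
4 | sodium 7-(triphenyl-λ5-phosphanylidene)heptanoate (ylide) | [Na+].[O-]C(=O)CCCCCC=P(c1ccccc1)(c1ccccc1)c1ccccc1 | intermediate
5 | sodium (7Z)-8-(4,5-dibromofuran-2-yl)oct-7-enoate | [Na+].[O-]C(=O)CCCCC/C=C\c1cc(Br)c(Br)o1 | intermediate
6 | methyl (7Z)-8-(4,5-dibromofuran-2-yl)oct-7-enoate (Z major, Z/E mixture) | COC(=O)CCCCC/C=C\c1cc(Br)c(Br)o1 | intermediate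
7 | methyl 8-(4,5-dibromofuran-2-yl)octanoate | COC(=O)CCCCCCCc1cc(Br)c(Br)o1 | intermediate
8 | methyl 8-(4-bromo-5-ethynylfuran-2-yl)octanoate | COC(=O)CCCCCCCc1cc(Br)c(C#C)o1 | intermediate
9 | methyl (10E)-11-bromo-9,12-dioxotetradec-10-en-13-ynoate (the two acyl groups cis) | COC(=O)CCCCCCCC(=O)/C=C(/Br)C(=O)C#C | intermediate
10 | methyl (10E)-11-bromo-14-iodo-9-oxo-12-[(trimethylsilyl)oxy]tetradeca-10,12,13-trienoate (allene axis racemic) | COC(=O)CCCCCCCC(=O)/C=C(/Br)C(O[Si](C)(C)C)=C=CI | intermediate
11 | methyl 8-[(1S,5Z)-3-bromo-5-(iodomethylidene)-4-oxo-1-[(trimethylsilyl)oxy]cyclopent-2-en-1-yl]octanoate | I/C=C1\C(=O)C(Br)=C[C@@]1(O[Si](C)(C)C)CCCCCCCC(=O)OC | intermediate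
12 | methyl 8-[(1S,5Z)-3-bromo-1-hydroxy-5-(iodomethylidene)-4-oxocyclopent-2-en-1-yl]octanoate | I/C=C1\C(=O)C(Br)=C[C@@]1(O)CCCCCCCC(=O)OC | intermediate
13 | (E)-2-(but-1-en-1-yl)-4,4,5,5-tetramethyl-1,3,2-dioxaborolane | CC/C=C/B1OC(C)(C)C(C)(C)O1 | starting material
14 | methyl 8-[(1S,5Z)-3-bromo-1-hydroxy-4-oxo-5-[(2E)-pent-2-en-1-ylidene]cyclopent-2-en-1-yl]octanoate | CC/C=C/C=C1\C(=O)C(Br)=C[C@@]1(O)CCCCCCCC(=O)OC | target

**Step count and risks**
Total steps: 6. Longest linear sequence: 6 (furfural 1 → 14).

Most likely to fail, in order: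

- **Step 5.** Iodide may add to or exchange with the bromo-ene-dione, and an achiral TMSI-only background closure or cis→trans isomerisation of 9 may erode ee or yield. Fallback, setting out from 8: generate 9 with DMDO as before and close it with TMSI and catalytic TMSOTf but no chiral catalyst. This gives the racemic silyl ether F1, which is hydrolysed to the racemic iodo-enone F2. The enantiomers of F2 are separated by preparative chiral SFC on an amylose carbamate phase, and the (1S)-enantiomer rejoins the route at 12. The stereocentre then comes from resolution instead of catalysis.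

- **Step 6.** Pd may also insert into the ring C–Br, the vinyl-Pd intermediate may leak Z→E, or the aqueous base may attack the β-iodoenone. Fallback, setting out from 12: a Pd-free, base-free copper(I) thiophene-2-carboxylate-mediated coupling (NMP, 0 °C) with tributyl[(1E)-but-1-en-1-yl]stannane F3, which is made from but-1-yne and Bu3SnH with catalytic Pd. This returns to the route at 14.

- **Step 4.** Double coupling or oligomerisation of the free alkyne may occur. Fallback, setting out from 7: selective Br/Mg exchange at C5 with i-PrMgCl·LiCl (THF, −40 °C) gives furylmagnesium chloride F4. DMF converts it to methyl 8-(4-bromo-5-formylfuran-2-yl)octanoate F5. Ohira–Bestmann homologation (dimethyl (1-diazo-2-oxopropyl)phosphonate, K2CO3, MeOH) then returns to the route at 8. The alkyne is thus built by C1 homologation instead of cross-coupling.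

**Further compounds**
F1 | step 5 | racemic methyl 8-[(5Z)-3-bromo-5-(iodomethylidene)-4-oxo-1-[(trimethylsilyl)oxy]cyclopent-2-en-1-yl]octanoate | I/C=C1\C(=O)C(Br)=CC1(O[Si](C)(C)C)CCCCCCCC(=O)OC
F2 | step 5 | racemic methyl 8-[(5Z)-3-bromo-1-hydroxy-5-(iodomethylidene)-4-oxocyclopent-2-en-1-yl]octanoate | I/C=C1\C(=O)C(Br)=CC1(O)CCCCCCCC(=O)OC
F3 | step 6 | tributyl[(1E)-but-1-en-1-yl]stannane | CC/C=C/[Sn](CCCC)(CCCC)CCCC
F4 | step 4 | methyl 8-[4-bromo-5-(chloromagnesio)furan-2-yl]octanoate | COC(=O)CCCCCCCc1cc(Br)c([Mg]Cl)o1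
F5 | step 4 | methyl 8-(4-bromo-5-formylfuran-2-yl)octanoate | COC(=O)CCCCCCCc1cc(Br)c(C=O)o1
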